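**Retrosynthetic overview**
- Isoamoritin ⇒ open the O1–C2 bond (retro-oxa-Michael, the chalcone isomerase step) to the fully unprotected 3,2',4',6'-tetrahydroxy-4-methoxy-5,3',5'-triprenylchalcone. Forward, a catalytic enantioselective 6-endo-trig cyclisation is the last step and sets C2 (S) directly. The A ring is symmetric about its C1'–C4' axis, so either ortho-OH gives the same flavanone.
- Chalcone ⇒ protecting-group-free Claisen–Schmidt condensation of 3,5-diprenylphloroacetophenone with 3-hydroxy-4-methoxy-5-prenylbenzaldehyde.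
- Ketone ⇒ phloroacetophenone + 2 prenyl bromide (phenolate C-prenylation, the laboratory counterpart of aromatic prenyl transfer).
- Aldehyde ⇒ 3-bromo-4,5-dihydroxybenzaldehyde by 4-O-methylation, then Pd prenyl coupling (the 5'-prenyl is meta to the OH, so phenolate alkylation or Claisen rearrangement cannot place it).
- Ring order: A and B rings are bought; the pyranone C ring is the only ring formed, and it is formed last.

**Assumptions**
- 3-Bromo-4,5-dihydroxybenzaldehyde is bought (it is also one AlCl3/pyridine demethylation away from 5-bromovanillin).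
- The quinidine-derived thiourea is taken as the pseudoenantiomer that gives 2S (Si-face attack at Cβ); one analytical run confirms this, and the equally available quinine-derived catalyst gives the antipode.

**Route**

Step 1
Reactants: 1 2,4,6-trihydroxyacetophenone (phloroacetophenone), 2 prenyl bromide (1-bromo-3-methylbut-2-ene; 2.2 equiv)
Product: 3 1-[2,4,6-trihydroxy-3,5-bis(3-methylbut-2-en-1-yl)phenyl]ethan-1-one (3,5-diprenylphloroacetophenone)
Conditions: 10% aq KOH, 0 °C to rt, 2 h, Ar; acidic work-up, chromatography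
Reagents that add atoms: prenyl bromide (2), CC(C)=CCBr
Why: In water the phloroglucinol-type phenolate reacts at carbon, so two successive SN2 C-alkylations by the primary allylic bromide (phenolate C-prenylation) fill the only two free ring positions; mono- and over-prenylated by-products are separated and the mono-prenyl ketone is resubmitted.

Step 2
Reactants: 4 3-bromo-4,5-dihydroxybenzaldehyde, 5 iodomethane (1.1 equiv)
Product: 6 3-bromo-5-hydroxy-4-methoxybenzaldehyde
Conditions: Li2CO3 (1.1 equiv), DMF, 40 °C, 16 h
Reagents that add atoms: iodomethane (5), CI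
Why: Only the 4-OH (para to the formyl group, ortho to bromine) is acidic enough to be deprotonated by Li2CO3, so the Williamson O-methylation occurs there and leaves the 5-OH free.

Step 3
Reactants: 6 3-bromo-5-hydroxy-4-methoxybenzaldehyde, 7 tributyl(3-methylbut-2-en-1-yl)stannane (1.3 equiv)
Product: 8 3-hydroxy-4-methoxy-5-(3-methylbut-2-en-1-yl)benzaldehyde
Conditions: Pd(PPh3)4 (5 mol%), DMF, 95 °C, 12 h, Ar
Reagents that add atoms: tributyl(3-methylbut-2-en-1-yl)stannane (7), CCCC[Sn](CCCC)(CCCC)CC=C(C)C
Why: Migita–Kosugi–Stille coupling tolerates the free phenol and the aldehyde, and reductive elimination from the aryl(prenyl)palladium intermediate occurs at the unsubstituted allyl terminus to give the linear prenyl arene rather than the 1,1-dimethylallyl isomer.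

Step 4
Reactants: 3 3,5-diprenylphloroacetophenone, 8 3-hydroxy-4-methoxy-5-(3-methylbut-2-en-1-yl)benzaldehyde (1.3 equiv)
Product: 10 3,2',4',6'-tetrahydroxy-4-methoxy-5,3',5'-triprenylchalcone [(2E)-3-[3-hydroxy-4-methoxy-5-(3-methylbut-2-en-1-yl)phenyl]-1-[2,4,6-trihydroxy-3,5-bis(3-methylbut-2-en-1-yl)phenyl]prop-2-en-1-one], via aldol adduct 9 (not isolated)
Conditions: KOH (50% aq, 30 equiv), EtOH, 0 °C to rt, 72 h, Ar, dark; inverse quench into ice-cold dilute acid (pH 3–4), cold extraction, rapid chromatography on acid-washed silica to remove any flavanone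
Reagents that add atoms: none
Why: Claisen–Schmidt aldol condensation in which the aldehyde stays electrophilic because its phenoxide is meta to the formyl group, aldol 9 dehydrates by E1cB to the conjugated E-enone, and strong base holds the product as the ring-open chalcone polyphenolate, which cold acidification releases as 10 before it can cyclise.

Step 5
Reactants: 10 3,2',4',6'-tetrahydroxy-4-methoxy-5,3',5'-triprenylchalcone
Product: 12 isoamoritin [(2S)-5,7-dihydroxy-2-[3-hydroxy-4-methoxy-5-(3-methylbut-2-en-1-yl)phenyl]-6,8-bis(3-methylbut-2-en-1-yl)-2,3-dihydro-4H-chromen-4-one], via enol tautomer 11 (not isolated)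
Conditions: thiourea from 9-amino-9-deoxy-epi-quinidine and 3,5-bis(trifluoromethyl)phenyl isothiocyanate (10 mol%), toluene/CH2Cl2 9:1 (0.05 M), −20 °C, 48–72 h; cold 0.5 M citric acid wash; recrystallise to upgrade ee
Reagents that add atoms: none
Why: Proposed new method: a chalcone isomerase mimic in which the quinuclidine nitrogen acts as general base toward an ortho-OH while the thiourea, reinforced by the internal hydrogen bond from the other ortho-OH to the carbonyl, binds the enone, so the phenoxide is delivered to the Si face of Cβ in a 6-endo-trig oxa-Michael addition that sets C2 as S; enol 11 then ketonises without touching C2, and the 5-OH···O=C4 hydrogen bond of the product disfavours retro-Michael racemisation; the closest known reaction type is the bifunctional cinchona-thiourea-catalysed enantioselective intramolecular oxa-Michael cyclisation of ester-activated 2'-hydroxychalcones, here extended to an unactivated, unprotected polyphenolic chalcone.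

**Compound list**
1 | 2,4,6-trihydroxyacetophenone | CC(=O)c1c(O)cc(O)cc1O | starting material
2 | prenyl bromide (1-bromo-3-methylbut-2-ene) | CC(C)=CCBr | starting material
3 | 1-[2,4,6-trihydroxy-3,5-bis(3-methylbut-2-en-1-yl)phenyl]ethan-1-one | CC(=O)c1c(O)c(CC=C(C)C)c(O)c(CC=C(C)C)c1O | intermediate
4 | 3-bromo-4,5-dihydroxybenzaldehyde | O=Cc1cc(O)c(O)c(Br)c1 | starting material
5 | iodomethane | CI | starting material
6 | 3-bromo-5-hydroxy-4-methoxybenzaldehyde | COc1c(O)cc(C=O)cc1Br | intermediate
7 | tributyl(3-methylbut-2-en-1-yl)stannane | CCCC[Sn](CCCC)(CCCC)CC=C(C)C | starting material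
8 | 3-hydroxy-4-methoxy-5-(3-methylbut-2-en-1-yl)benzaldehyde | COc1c(O)cc(C=O)cc1CC=C(C)C | intermediate
9 | aldol adduct, racemic 3-hydroxy-3-[3-hydroxy-4-methoxy-5-(3-methylbut-2-en-1-yl)phenyl]-1-[2,4,6-trihydroxy-3,5-bis(3-methylbut-2-en-1-yl)phenyl]propan-1-one | COc1c(O)cc(C(O)CC(=O)c2c(O)c(CC=C(C)C)c(O)c(CC=C(C)C)c2O)cc1CC=C(C)C | intermediate (not isolated)
10 | (2E)-3-[3-hydroxy-4-methoxy-5-(3-methylbut-2-en-1-yl)phenyl]-1-[2,4,6-trihydroxy-3,5-bis(3-methylbut-2-en-1-yl)phenyl]prop-2-en-1-one | COc1c(O)cc(/C=C/C(=O)c2c(O)c(CC=C(C)C)c(O)c(CC=C(C)C)c2O)cc1CC=C(C)C | intermediate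
11 | enol tautomer, (2S)-2-[3-hydroxy-4-methoxy-5-(3-methylbut-2-en-1-yl)phenyl]-6,8-bis(3-methylbut-2-en-1-yl)-2H-chromene-4,5,7-triol | COc1c(O)cc([C@@H]2C=C(O)c3c(O)c(CC=C(C)C)c(O)c(CC=C(C)C)c3O2)cc1CC=C(C)C | intermediate (not isolated)
12 | isoamoritin, (2S)-5,7-dihydroxy-2-[3-hydroxy-4-methoxy-5-(3-methylbut-2-en-1-yl)phenyl]-6,8-bis(3-methylbut-2-en-1-yl)-2,3-dihydro-4H-chromen-4-one | COc1c(O)cc([C@@H]2CC(=O)c3c(O)c(CC=C(C)C)c(O)c(CC=C(C)C)c3O2)cc1CC=C(C)C | target

**Step count**
Total steps: 5. Longest linear sequence: 4 (4 → 6 → 8 → 10 → 12).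

**Three steps most likely to fail**

Step 5 is the most likely to fail. No asymmetric catalyst has been shown to work on an unactivated, unprotected 2',6'-dihydroxychalcone, so both the level and the sense of induction are open. Background cyclisation and amine-mediated retro-Michael reaction can also erode ee. The fallback sets out from 10: cyclisation without induction (NaOAc, EtOH, reflux) gives racemic isoamoritin F1. Preparative chiral SFC on an amylose tris(3,5-dimethylphenylcarbamate) phase then returns to the route at 12 and leaves (2R)-isoamoritin F2. F2 is reopened to 10 in aq KOH/EtOH with a cold acid quench and recycled.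

Step 4 is the second risk. The polyphenolate of 3 enolises poorly, so conversion may be low, and 10 can cyclise to racemic flavanone during work-up. The fallback sets out from 3 and 8: MOMCl/i-Pr2NEt in CH2Cl2 converts 3 into 1-[2-hydroxy-4,6-bis(methoxymethoxy)-3,5-bis(3-methylbut-2-en-1-yl)phenyl]ethan-1-one F3 and 8 into 4-methoxy-3-(methoxymethoxy)-5-(3-methylbut-2-en-1-yl)benzaldehyde F4. Claisen–Schmidt condensation of these two (KOH, EtOH/H2O, rt) now runs on a mono-phenolate and gives the tris-MOM chalcone F5. 3 M HCl/MeOH at rt removes the three MOM groups and rejoins the route at 10.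

Step 3 is the third risk. The prenyl stannane can transfer through either allyl terminus, and the free phenol may slow the coupling. The fallback sets out from 6: Stille coupling with allyltributylstannane (Pd(PPh3)4, DMF, 90 °C), where no α/γ question exists, gives 3-allyl-5-hydroxy-4-methoxybenzaldehyde F6. Cross-metathesis with excess 2-methyl-2-butene (Grubbs II, CH2Cl2, 40 °C) turns the allyl group into the prenyl group and rejoins the route at 8.

**Further compounds**
F1 | step 5 | racemic isoamoritin | COc1c(O)cc(C2CC(=O)c3c(O)c(CC=C(C)C)c(O)c(CC=C(C)C)c3O2)cc1CC=C(C)C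
F2 | step 5 | (2R)-isoamoritin | COc1c(O)cc([C@H]2CC(=O)c3c(O)c(CC=C(C)C)c(O)c(CC=C(C)C)c3O2)cc1CC=C(C)C
F3 | step 4 | 1-[2-hydroxy-4,6-bis(methoxymethoxy)-3,5-bis(3-methylbut-2-en-1-yl)phenyl]ethan-1-one | CC(=O)c1c(O)c(CC=C(C)C)c(OCOC)c(CC=C(C)C)c1OCOC
F4 | step 4 | 4-methoxy-3-(methoxymethoxy)-5-(3-methylbut-2-en-1-yl)benzaldehyde | COCOc1cc(C=O)cc(CC=C(C)C)c1OC
F5 | step 4 | (2E)-1-[2-hydroxy-4,6-bis(methoxymethoxy)-3,5-bis(3-methylbut-2-en-1-yl)phenyl]-3-[4-methoxy-3-(methoxymethoxy)-5-(3-methylbut-2-en-1-yl)phenyl]prop-2-en-1-one | COCOc1cc(/C=C/C(=O)c2c(O)c(CC=C(C)C)c(OCOC)c(CC=C(C)C)c2OCOC)cc(CC=C(C)C)c1OC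
F6 | step 3 | 3-allyl-5-hydroxy-4-methoxybenzaldehyde | C=CCc1cc(C=O)cc(O)c1OC
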